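**Retrosynthetic overview**

1. Feature: each CH(iPr) carbon joins an aromatic carbon ortho to a phenol oxygen to C2 of a 4,4,6,6-tetramethylcyclohexane-1,3,5-trione. The five atoms phenol O, aryl C, CH(iPr), trione C2 and one flanking trione C=O are an opened 4-isopropyl-3,4-dihydrocoumarin; the other four ring carbons (two C=O, two CMe2) are the atoms of dimethylketene dimer.
2. Last disconnection, both arms at once: the trione C2–C(=O) and CMe2–C(=O) bonds, leading back to a 6-hexanoyl bis-dihydrocoumarin and two molecules of 2,2,4,4-tetramethylcyclobutane-1,3-dione.
3. Before that: the hexanoyl–aryl bond by Fries shift of the phenol hexanoate, and the two benzylic C–H bonds by twofold asymmetric CuH conjugate reduction of a bis-coumarin.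
4. Both pyranone rings come from two Pechmann condensations of phloroglucinol with ethyl 4-methyl-3-oxopentanoate.
5. Ring order: benzene ring bought; first pyranone; second pyranone (angular fusion); last, both carbocyclic trione rings together, each formed as its pyranone ring opens.

Key step: step 8

Assumption: the second Pechmann annulation is taken to occur at C8/O7 of 3 (angular isomer 4); annulation at C6 would give isomeric bis-coumarins with the same C/O pattern round the benzene ring, which would lead to the same target, and the target is written as one enol tautomer of each trione.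

**Route**

Step 1
Reactants: 1 phloroglucinol; 2 ethyl 4-methyl-3-oxopentanoate (1.0 equiv)
Product: 3 5,7-dihydroxy-4-isopropylcoumarin
Conditions: conc. H2SO4, 0 °C to rt
Reagents that add atoms: none
Why: Pechmann condensation: acid-promoted attack of the symmetrical triphenol on the ketone of 2, lactonisation with loss of ethanol and dehydration should give the 4-isopropylcoumarin, and one equivalent of 2 at low temperature should hold the reaction at mono-annulation.

Step 2
Reactants: 3 5,7-dihydroxy-4-isopropylcoumarin; 2 ethyl 4-methyl-3-oxopentanoate (1.5 equiv)
Product: 4 5-hydroxy-4,10-diisopropyl-2H,8H-pyrano[2,3-f]chromene-2,8-dione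
Conditions: CH3SO3H, 60 °C; crystallisation
Reagents that add atoms: none
Why: a second Pechmann condensation under more forcing acid should engage C8, the ring carbon between O1 and the 7-hydroxyl, and close through O7, which puts the new isopropyl group next to the ring oxygen and away from the 5-hydroxyl.

Step 3
Reactants: 4 5-hydroxy-4,10-diisopropyl-2H,8H-pyrano[2,3-f]chromene-2,8-dione
Product: 5 5-(tert-butyldimethylsilyloxy)-4,10-diisopropyl-2H,8H-pyrano[2,3-f]chromene-2,8-dione
Conditions: TBSCl, imidazole, DMF, 40 °C
Reagents that add atoms: tert-butyldimethylsilyl chloride, CC(C)(C)[Si](C)(C)Cl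
Why: silylation of the one phenol removes the acidic O–H that would quench the copper hydride and consume hydrosilane in the next step, and an aryl silyl ether should survive those conditions.

Step 4
Reactants: 5 5-(tert-butyldimethylsilyloxy)-4,10-diisopropyl-2H,8H-pyrano[2,3-f]chromene-2,8-dione
Product: 6 (4R,10R)-5-(tert-butyldimethylsilyloxy)-4,10-diisopropyl-3,4,9,10-tetrahydro-2H,8H-pyrano[2,3-f]chromene-2,8-dione
Conditions: Cu(OAc)2·H2O (5 mol%), (R)-DTBM-SEGPHOS (5.5 mol%), (EtO)2MeSiH (2.5 equiv), t-BuOH (2.5 equiv), THF/toluene, 0 °C to rt; SiO2 chromatography
Reagents that add atoms: none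
Why: asymmetric conjugate reduction of coumarins by a bisphosphine-ligated hydride of monovalent copper (made from the divalent copper acetate and the silane): hydride should go to C4 and C10 on the face fixed by the ligand and t-BuOH protonates the copper enolate; the (R)-ligand is assigned to the 4R,10R series by analogy with 4-substituted coumarins and is checked on the silyl ether of 3 first (the antipode is used if the check demands it), and because the two like centres are set independently most mismatched events fall into the (4R,10S)/(4S,10R) diastereomers removed by chromatography, so the enantiomeric purity of 6 should exceed the per-event selectivity.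

Step 5
Reactants: 6 (4R,10R)-5-(tert-butyldimethylsilyloxy)-4,10-diisopropyl-3,4,9,10-tetrahydro-2H,8H-pyrano[2,3-f]chromene-2,8-dione
Product: 7 (4R,10R)-5-hydroxy-4,10-diisopropyl-3,4,9,10-tetrahydro-2H,8H-pyrano[2,3-f]chromene-2,8-dione
Conditions: Bu4NF, AcOH, THF, 0 °C; recrystallisation
Reagents that add atoms: none
Why: fluoride cleavage of the aryl silyl ether, buffered with acetic acid so that the two base-sensitive aryl lactones stay closed; recrystallisation should remove residual unlike isomer.

Step 6
Reactants: 7 (4R,10R)-5-hydroxy-4,10-diisopropyl-3,4,9,10-tetrahydro-2H,8H-pyrano[2,3-f]chromene-2,8-dione; 8 hexanoyl chloride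
Product: 9 (4R,10R)-2,8-dioxo-4,10-diisopropyl-3,4,9,10-tetrahydro-2H,8H-pyrano[2,3-f]chromen-5-yl hexanoate
Conditions: Et3N, DMAP (cat.), CH2Cl2, 0 °C
Reagents that add atoms: none
Why: DMAP-catalysed O-acylation of the phenol; the amine base is too weak to enolise or open the lactones, and the benzylic centres are not involved.

Step 7
Reactants: 9 (4R,10R)-2,8-dioxo-4,10-diisopropyl-3,4,9,10-tetrahydro-2H,8H-pyrano[2,3-f]chromen-5-yl hexanoate
Product: 10 (4R,10R)-6-hexanoyl-5-hydroxy-4,10-diisopropyl-3,4,9,10-tetrahydro-2H,8H-pyrano[2,3-f]chromene-2,8-dione
Conditions: TiCl4 (3 equiv), ClCH2CH2Cl, 80 °C; then cold 1 M HCl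
Reagents that add atoms: none
Why: Fries rearrangement: the hexanoyl acylium released from the titanium-bound ester should attack C6, the only unsubstituted ring carbon and ortho to the titanium phenoxide, and the chelated ortho-acyl phenol is the stable outcome; the tethered lactone acyl groups cannot reach that position.

Step 8
Reactants: 10 (4R,10R)-6-hexanoyl-5-hydroxy-4,10-diisopropyl-3,4,9,10-tetrahydro-2H,8H-pyrano[2,3-f]chromene-2,8-dione; 11 2,2,4,4-tetramethylcyclobutane-1,3-dione (2.2 equiv)
Product: 13 Myrtucommulone F, via ring-opened bis(beta-keto lactone) 12 (not isolated)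
Conditions: LiN(SiMe3)2 (3.1 equiv), THF, −78 °C; 11, −78 to −30 °C; LiN(SiMe3)2 (2.5 equiv), −30 °C to rt; cold 1 M HCl
Reagents that add atoms: none
Why: Proposed new method: the first charge of LiN(SiMe3)2 should give the phenoxide and the two aryl-lactone enolates, whose carbons C3 and C9 add to a strained, non-enolisable carbonyl of 11; each cyclobutoxide then opens by retro-Claisen fragmentation to the chain C3-CO-CMe2-CO-CHMe2 (12, resting as its beta-keto lactone enolate), and the second charge of base forms the isopropyl ketone enolate, whose CMe2 carbon acylates at C2 or C8 either by direct addition-elimination or after reversible loss of the tethered aryloxide to an acylketene. The closest known reaction types are the nucleophilic ring opening of 11 to 2,2,4-trimethyl-3-oxopentanoyl derivatives, its base-induced conversion into hexamethylcyclohexane-1,3,5-trione, and the Dieckmann closure of 3,5-dioxo esters to cyclic triketones. Each of the two cyclohexanetrione rings closes by a 6-(enolendo)-exo-trig C-acylation in which the ring oxygen of the pyranone leaves, so that each carbocycle forms as its lactone opens and the phenoxide appears where the target carries OH. No stereocentre is created, since C2 of each trione ends as an enolate carbon, and the two benzylic centres, which hold neither an acidic hydrogen nor a leaving group, are carried through unchanged. The step needs the two lactone CH2 groups to react ahead of the hexanoyl CH2 and the aryl ketone carbonyl: the ortho phenoxide formed first turns the ketone into a vinylogous carboxylate that is a weak acid and a poor electrophile, the alpha hydrogens of an aryl ester are the more acidic ones, and only a slight excess over two equivalents of 11 is offered. Enol lactones from O-acylation are themselves acyl donors and should revert, which leaves the doubly stabilised triketone anions as the sink.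

**Compound list**

1 | phloroglucinol (benzene-1,3,5-triol) | Oc1cc(O)cc(O)c1 | starting material
2 | ethyl 4-methyl-3-oxopentanoate | CCOC(=O)CC(=O)C(C)C | starting material
3 | 5,7-dihydroxy-4-isopropylcoumarin | O=C1C=C(C(C)C)c2c(O)cc(O)cc2O1 | intermediate
4 | 5-hydroxy-4,10-diisopropyl-2H,8H-pyrano[2,3-f]chromene-2,8-dione | O=C1C=C(C(C)C)c2c(O)cc3OC(=O)C=C(C(C)C)c3c2O1 | intermediate
5 | 5-(tert-butyldimethylsilyloxy)-4,10-diisopropyl-2H,8H-pyrano[2,3-f]chromene-2,8-dione | O=C1C=C(C(C)C)c2c(O[Si](C)(C)C(C)(C)C)cc3OC(=O)C=C(C(C)C)c3c2O1 | intermediate
6 | (4R,10R)-5-(tert-butyldimethylsilyloxy)-4,10-diisopropyl-3,4,9,10-tetrahydro-2H,8H-pyrano[2,3-f]chromene-2,8-dione | O=C1C[C@H](C(C)C)c2c(O[Si](C)(C)C(C)(C)C)cc3OC(=O)C[C@H](C(C)C)c3c2O1 | intermediate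
7 | (4R,10R)-5-hydroxy-4,10-diisopropyl-3,4,9,10-tetrahydro-2H,8H-pyrano[2,3-f]chromene-2,8-dione | O=C1C[C@H](C(C)C)c2c(O)cc3OC(=O)C[C@H](C(C)C)c3c2O1 | intermediate
8 | hexanoyl chloride | CCCCCC(Cl)=O | starting material
9 | (4R,10R)-2,8-dioxo-4,10-diisopropyl-3,4,9,10-tetrahydro-2H,8H-pyrano[2,3-f]chromen-5-yl hexanoate | CCCCCC(=O)Oc1cc2OC(=O)C[C@H](C(C)C)c2c2OC(=O)C[C@H](C(C)C)c12 | intermediate
10 | (4R,10R)-6-hexanoyl-5-hydroxy-4,10-diisopropyl-3,4,9,10-tetrahydro-2H,8H-pyrano[2,3-f]chromene-2,8-dione | CCCCCC(=O)c1c(O)c2[C@@H](C(C)C)CC(=O)Oc2c2[C@@H](C(C)C)CC(=O)Oc12 | intermediate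
11 | 2,2,4,4-tetramethylcyclobutane-1,3-dione (dimethylketene dimer) | CC1(C)C(=O)C(C)(C)C1=O | starting material
12 | 6-hexanoyl-5-hydroxy-4,10-diisopropyl-3,9-bis(2,2,4-trimethyl-3-oxopentanoyl)-3,4,9,10-tetrahydro-2H,8H-pyrano[2,3-f]chromene-2,8-dione (benzylic centres as in 10; C3 and C9 undefined, present as enolates) | CCCCCC(=O)c1c(O)c2[C@@H](C(C)C)C(C(=O)C(C)(C)C(=O)C(C)C)C(=O)Oc2c2[C@@H](C(C)C)C(C(=O)C(C)(C)C(=O)C(C)C)C(=O)Oc12 | intermediate
13 | Myrtucommulone F (both benzylic centres R in the enol form drawn) | CCCCCC(=O)c1c(O)c([C@H](C2=C(O)C(C)(C)C(=O)C(C)(C)C2=O)C(C)C)c(O)c([C@H](C2=C(O)C(C)(C)C(=O)C(C)(C)C2=O)C(C)C)c1O | target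

**Count**

Total steps: 8. Longest linear sequence: 8 steps (1 to 13).

**Steps most likely to fail**

Step 8. The beta-branched lactone enolates may add too slowly to the tetrasubstituted carbonyl of 11 before they decay by aryloxide loss. The cascade may also stall after ring opening, once the isobutyryl enolate has been quenched by the new acidic C–H. Enolisation of the hexanoyl CH2 followed by Baker–Venkataraman-type acyl transfer from the neighbouring lactone is a further drain. The fallback sets out from 10 and makes the two bonds of each arm in separate, known operations. The lithium enolates of 10 (LiN(SiMe3)2, THF, −78 °C, extra base for the acidic product) are C-acylated in a Claisen acylation with 2,2,4-trimethyl-3-oxopentanoyl chloride F1, itself made from 11 by ring opening with dry HCl and catalytic ZnCl2. The bis(beta-keto lactone) 12 is isolated after acidic work-up and closed in a separate Dieckmann condensation with KOt-Bu in THF, the known closure of a 3,5-dioxo ester to a cyclic triketone. This comes back to the route at 13.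

Step 4. 1,2-Reduction of the activated aryl lactone carbonyls may run alongside the conjugate reduction and leave a mixture of lactone and lactol oxidation levels, and hydride delivery at C4 next to the silyloxy group may be slow. The fallback sets out from 5 and drives the reduction deliberately to one oxidation level. The same CuH catalyst with a large excess of (EtO)2MeSiH and t-BuOH should take both rings to the lactols, giving (4R,10R)-bis-lactol F2 as an anomer mixture, which is freed from the unlike isomers by chromatography. Both lactol carbons are then oxidised with Ag2CO3 on Celite in hot toluene (or pyridinium chlorochromate, C5H5NH[CrO3Cl], in CH2Cl2). This comes back to the route at 6.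

Step 7. The Lewis acid may ionise the lactone aryl esters as well as the hexanoate, which would lead to intermolecular acyl scrambling, or the hexanoyl group may simply be lost without C-acylation at the crowded position. The fallback sets out from 9 and uses a photo-Fries rearrangement (254 nm, degassed MeCN, quartz vessel, rt). This is a radical-pair acyl shift under neutral conditions, with the only free ortho position as the site of recombination. It comes back to the route at 10 and makes no compound outside the list (F0).

**Further compounds**

F1 | step 8 | 2,2,4-trimethyl-3-oxopentanoyl chloride | CC(C)C(=O)C(C)(C)C(Cl)=O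
F2 | step 4 | (4R,10R)-5-(tert-butyldimethylsilyloxy)-4,10-diisopropyl-3,4,9,10-tetrahydro-2H,8H-pyrano[2,3-f]chromene-2,8-diol (anomer mixture) | OC1C[C@H](C(C)C)c2c(O[Si](C)(C)C(C)(C)C)cc3OC(O)C[C@H](C(C)C)c3c2O1
F0 | step 7 | none | none
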